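**Retrosynthetic overview**
1. The quinone (ring B) is unveiled last, from a MOM-protected p-methoxyphenol, by deprotection and oxidative demethylation.
2. Key step: ring C and the C-3 stereocentre are made together. The triflate of a 1-aryl-3-aryloxypropan-2-ol ionises with a 1,2-aryl shift through a phenonium ion, and ring A closes onto it (6-endo Friedel–Crafts).
3. That alcohol comes from the lithiated ring B arene and the (S)-glycidyl ether of 2,3,4-trimethoxyphenol; (R)-epichlorohydrin supplies the stereocentre.
4. Both oxygenated benzene rings are built by ring expansion of squarate-derived 4-alkenylcyclobutenones (vinyl for ring A, 1-methoxyvinyl for ring B), starting from squaric acid.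
5. Order of ring formation: rings A and B (cyclobutenone to benzene), then ring C (pyran), then the quinone oxidation level.

Assumption: the single stereocentre (C-3 of the chroman; numbering O-1, C-2, C-3, C-4) is read from the SMILES as S.

**Route**

Step 1
Reactants: 1 squaric acid
Product: 2 dimethyl squarate (3,4-dimethoxycyclobut-3-ene-1,2-dione)
Conditions: HC(OMe)3, MeOH, reflux, 24 h
Reagents that add atoms: trimethyl orthoformate, COC(OC)OC
Why: O-methylation of the vinylogous acid with the orthoformate as methyl donor and water scavenger (Fischer-type esterification), the standard preparation of this diester.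

Step 2
Reactants: 2 dimethyl squarate; 3 vinyl bromide
Product: 6 4-ethenyl-2,3,4-trimethoxycyclobut-2-en-1-one, via vinyllithium 4 (not isolated), via lithium alkoxide 5 (not isolated)
Conditions: 3, t-BuLi (2 equiv), Et2O, −78 °C; then 2, THF, −78 °C; then MeOTf, −78 → 0 °C
Reagents that add atoms: methyl trifluoromethanesulfonate, COS(=O)(=O)C(F)(F)F
Why: Bromine–lithium exchange, 1,2-addition of the alkenyllithium to one squarate carbonyl (Moore/Liebeskind squarate chemistry) and O-methylation of the tertiary alkoxide in the same flask.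

Step 3
Reactants: 6 4-ethenyl-2,3,4-trimethoxycyclobut-2-en-1-one
Product: 8 2,3,4-trimethoxyphenol, via dienylketene 7 (not isolated)
Conditions: p-xylene, 140 °C
Reagents that add atoms: none
Why: Moore-type thermal ring expansion of a 4-alkenylcyclobutenone: ring opening with the 4-methoxy group rotating outward gives ketene 7, which closes (6π) and enolises to the phenol, fixing the 1,2,3,4-tetraoxygenation of ring A.

Step 4
Reactants: 8 2,3,4-trimethoxyphenol; 9 (R)-epichlorohydrin
Product: 11 (2S)-2-[(2,3,4-trimethoxyphenoxy)methyl]oxirane, via chlorohydrin 10 (not isolated)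
Conditions: K2CO3, MeCN, 80 °C (9 in 3-fold excess)
Reagents that add atoms: none
Why: Phenoxide opens the epoxide at its CH2 and the alkoxide re-closes on the CH2Cl carbon (Williamson-type glycidylation); the stereocentre is never touched, and the descriptor changes from R to S only because the CIP ranks of the two CH2 groups swap.

Step 5
Reactants: 2 dimethyl squarate; 12 methyl vinyl ether
Product: 15 2,3-dimethoxy-4-(1-methoxyethenyl)-4-(methoxymethoxy)cyclobut-2-en-1-one, via 1-methoxyvinyllithium 13 (not isolated), via lithium alkoxide 14 (not isolated)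
Conditions: 12, t-BuLi, THF, −78 → 0 °C; then 2, −78 °C; then MOMCl, −78 °C → rt
Reagents that add atoms: chloromethyl methyl ether, COCCl
Why: α-Lithiation of the enol ether (acyl-anion-equivalent chemistry), 1,2-addition to the squarate carbonyl, and trapping of the tertiary alkoxide as its MOM ether, which marks the oxygen that later becomes a quinone carbonyl.

Step 6
Reactants: 15 2,3-dimethoxy-4-(1-methoxyethenyl)-4-(methoxymethoxy)cyclobut-2-en-1-one
Product: 18 1,2,3,5-tetramethoxy-4-(methoxymethoxy)benzene, via dienylketene 16 (not isolated), via hydroquinone monoether 17 (not isolated)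
Conditions: toluene, 110 °C; then NaH, MeI, THF/DMF, 0 °C → rt
Reagents that add atoms: iodomethane, CI
Why: The same Moore-type ring expansion gives the air-sensitive penta-oxygenated phenol 17, which is methylated in the same flask (Williamson etherification), leaving one ring C–H between two methoxy groups.

Step 7
Reactants: 18 1,2,3,5-tetramethoxy-4-(methoxymethoxy)benzene; 11 (2S)-2-[(2,3,4-trimethoxyphenoxy)methyl]oxirane
Product: 20 (2S)-1-[2,3,4,6-tetramethoxy-5-(methoxymethoxy)phenyl]-3-(2,3,4-trimethoxyphenoxy)propan-2-ol, via aryllithium 19 (not isolated)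
Conditions: n-BuLi, THF, 0 °C; then 11, BF3·OEt2, −78 °C; aqueous work-up
Reagents that add atoms: none
Why: Directed ortho-lithiation at the only ring C–H, then BF3-promoted opening of the terminal epoxide at its CH2 by the aryllithium; the stereocentre is not involved and stays S.

Step 8
Reactants: 20 (2S)-1-[2,3,4,6-tetramethoxy-5-(methoxymethoxy)phenyl]-3-(2,3,4-trimethoxyphenoxy)propan-2-ol
Product: 23 (3S)-6,7,8-trimethoxy-3-[2,3,4,6-tetramethoxy-5-(methoxymethoxy)phenyl]chroman, via triflate 21 (not isolated), via phenonium triflate 22 (not isolated)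
Conditions: Tf2O, 2,6-di-tert-butyl-4-methylpyridine, CH2Cl2, −78 → −20 °C
Reagents that add atoms: none
Why: Proposed new method: a stereoinvertive phenonium-relay cyclisation in which triflate 21 ionises with anchimeric assistance by the 2,4,6-oxygenated ring B (1,2-aryl shift with backside attack at C-3, so the (S)-carbinol gives the (S)-3-aryl centre) and the spirocyclopropane arenium ion 22 is opened at its distal CH2 by ring A in a 6-endo Friedel–Crafts alkylation (the proximal carbon is deactivated by the β-aryloxy group), forming the C-3–aryl bond, the C-4–C-4a bond and ring C in one operation; the closest known reaction types are intermolecular phenonium-ion Friedel–Crafts arylations of β-aryl alcohols in fluorinated alcohols, the 6-endo epoxy-arene cyclialkylation of aryl glycidyl ethers to 3-chromanols, and the 2,3-aryl shift of flavan-3-ol sulfonates to isoflavans.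

Step 9
Reactants: 23 (3S)-6,7,8-trimethoxy-3-[2,3,4,6-tetramethoxy-5-(methoxymethoxy)phenyl]chroman
Product: 25 2,3,5-trimethoxy-6-[(3S)-6,7,8-trimethoxychroman-3-yl]cyclohexa-2,5-diene-1,4-dione (target), via phenol 24 (not isolated)
Conditions: HCl (cat.), MeOH, 50 °C; then PhI(OAc)2, H2O, 0 °C
Reagents that add atoms: water, O
Why: Acidic acetal cleavage frees the only phenol, and PhI(OAc)2 converts this p-methoxyphenol into the p-quinone by oxidative demethylation, leaving the aryl ethers of ring A and the C-3 centre untouched.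

**Compound list**
1 | squaric acid (3,4-dihydroxycyclobut-3-ene-1,2-dione) | O=C1C(O)=C(O)C1=O | starting material
2 | dimethyl squarate (3,4-dimethoxycyclobut-3-ene-1,2-dione) | COC1=C(OC)C(=O)C1=O | intermediate
3 | vinyl bromide | C=CBr | starting material
4 | vinyllithium | [Li]C=C | intermediate
5 | lithium 1-ethenyl-2,3-dimethoxy-4-oxocyclobut-2-en-1-olate | [Li+].[O-]C1(C=C)C(OC)=C(OC)C1=O | intermediate
6 | 4-ethenyl-2,3,4-trimethoxycyclobut-2-en-1-one | COC1=C(OC)C(OC)(C=C)C1=O | intermediate
7 | (3Z)-2,3,4-trimethoxyhexa-1,3,5-trien-1-one (dienylketene) | C=C\C(OC)=C(OC)/C(OC)=C=O | intermediate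
8 | 2,3,4-trimethoxyphenol | COc1ccc(O)c(OC)c1OC | intermediate
9 | (R)-epichlorohydrin | ClC[C@H]1CO1 | starting material
10 | (2R)-1-chloro-3-(2,3,4-trimethoxyphenoxy)propan-2-ol | COc1ccc(OC[C@@H](O)CCl)c(OC)c1OC | intermediate
11 | (2S)-2-[(2,3,4-trimethoxyphenoxy)methyl]oxirane | COc1ccc(OC[C@@H]2CO2)c(OC)c1OC | intermediate
12 | methyl vinyl ether | COC=C | starting material
13 | 1-methoxyvinyllithium | [Li]C(=C)OC | intermediate
14 | lithium 2,3-dimethoxy-1-(1-methoxyethenyl)-4-oxocyclobut-2-en-1-olate | [Li+].[O-]C1(C(=C)OC)C(OC)=C(OC)C1=O | intermediate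
15 | 2,3-dimethoxy-4-(1-methoxyethenyl)-4-(methoxymethoxy)cyclobut-2-en-1-one | COCOC1(C(=C)OC)C(OC)=C(OC)C1=O | intermediate
16 | (3Z)-2,3,5-trimethoxy-4-(methoxymethoxy)hexa-1,3,5-trien-1-one (dienylketene) | C=C(OC)\C(OCOC)=C(OC)/C(OC)=C=O | intermediate
17 | 2,3,5-trimethoxy-4-(methoxymethoxy)phenol | COCOc1c(OC)c(OC)c(O)cc1OC | intermediate
18 | 1,2,3,5-tetramethoxy-4-(methoxymethoxy)benzene | COCOc1c(OC)c(OC)c(OC)cc1OC | intermediate
19 | [2,3,4,6-tetramethoxy-5-(methoxymethoxy)phenyl]lithium | COCOc1c(OC)c(OC)c(OC)c([Li])c1OC | intermediate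
20 | (2S)-1-[2,3,4,6-tetramethoxy-5-(methoxymethoxy)phenyl]-3-(2,3,4-trimethoxyphenoxy)propan-2-ol | COCOc1c(OC)c(OC)c(OC)c(C[C@H](O)COc2ccc(OC)c(OC)c2OC)c1OC | intermediate
21 | (2S)-1-[2,3,4,6-tetramethoxy-5-(methoxymethoxy)phenyl]-3-(2,3,4-trimethoxyphenoxy)propan-2-yl trifluoromethanesulfonate | COCOc1c(OC)c(OC)c(OC)c(C[C@H](OS(=O)(=O)C(F)(F)F)COc2ccc(OC)c(OC)c2OC)c1OC | intermediate
22 | phenonium triflate: spirocyclopropane arenium ion in which C-1 of ring B bridges the former benzylic CH2 and the (S)-configured carbon bearing CH2O–ring A; drawn as the para-oxocarbenium form | COCOC1=C(OC)C2(C[C@@H]2COc3ccc(OC)c(OC)c3OC)C(OC)=C(OC)C1=[O+]C.[O-]S(=O)(=O)C(F)(F)F | intermediate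
23 | (3S)-6,7,8-trimethoxy-3-[2,3,4,6-tetramethoxy-5-(methoxymethoxy)phenyl]chroman | COCOc1c(OC)c(OC)c(OC)c([C@H]2COc3c(OC)c(OC)c(OC)cc3C2)c1OC | intermediate
24 | 2,3,4,6-tetramethoxy-5-[(3S)-6,7,8-trimethoxychroman-3-yl]phenol | Oc1c(OC)c(OC)c(OC)c([C@H]2COc3c(OC)c(OC)c(OC)cc3C2)c1OC | intermediate
25 | 2,3,5-trimethoxy-6-[(3S)-6,7,8-trimethoxychroman-3-yl]cyclohexa-2,5-diene-1,4-dione | COC1=C(OC)C(=O)C([C@H]2COc3c(cc(OC)c(OC)c3OC)C2)=C(OC)C1=O | target

**Step count and risks**
Total steps: 9. Longest linear sequence: 7 (steps 1, 2, 3, 4, 7, 8, 9); the ring B branch (steps 1, 5, 6) joins at step 7.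

Step 8 (the proposed new cyclisation) is the most likely to fail. Ring A could capture the phenonium ion at the proximal carbon (5-exo) to give a 3-(arylmethyl)-2,3-dihydrobenzofuran, an ortho-methoxy group could participate in place of the arene, or elimination could win. The fallback uses known chemistry, sets out from 11 and 19, and comes back at 23. Epoxide 11 is cyclised with AuCl3/AgOTf (6-endo epoxy-arene cyclialkylation) to (3S)-6,7,8-trimethoxychroman-3-ol F1. Dess–Martin oxidation gives 6,7,8-trimethoxychroman-3-one F2. Aryllithium 19, transmetalated with CeCl3 to suppress enolisation, adds to F2 to give racemic 6,7,8-trimethoxy-3-[2,3,4,6-tetramethoxy-5-(methoxymethoxy)phenyl]chroman-3-ol F3. Dehydration (MsCl, Et3N, then DBU) gives 6,7,8-trimethoxy-3-[2,3,4,6-tetramethoxy-5-(methoxymethoxy)phenyl]-2H-chromene F4. Enantioselective hydrogenation of F4 with H2 and [Ir(cod)(tBu-PHOX)][B(C6H3(CF3)2)4], using the ligand enantiomer that delivers the S product, gives 23. Steps 7 and 8 are then not needed.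

Step 7 is the second risk: a 2,6-dialkoxyaryllithium may open the valuable glycidyl ether sluggishly, and BF3 may trigger cyclisation of 11. The fallback sets out from 19 and 8 and comes back at 20; it makes the C–C bond on the small chiral unit and joins the fragments by C–O bond formation. Aryllithium 19 opens an excess of (S)-epichlorohydrin F5 (BF3·OEt2, −78 °C) to give (2S)-1-chloro-3-[2,3,4,6-tetramethoxy-5-(methoxymethoxy)phenyl]propan-2-ol F6. K2CO3 in MeOH closes it to (2S)-2-{[2,3,4,6-tetramethoxy-5-(methoxymethoxy)phenyl]methyl}oxirane F7. The potassium phenoxide of 8 (K2CO3, DMF, 80 °C) opens F7 at the terminal carbon to give 20. Step 4 is then not needed.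

Step 4 is the third risk: direct displacement of chloride competes with the opening/re-closure path and gives the enantiomeric glycidyl ether, which would erode the ee of everything downstream. The fallback sets out from 8 and comes back at 11. Mitsunobu etherification of 8 with (R)-glycidol F8 (PPh3, DIAD, THF) alkylates the phenol at the primary carbinol without involving the epoxide or the stereocentre, giving 11 directly.

**Further compounds**
F1 | step 8 | (3S)-6,7,8-trimethoxychroman-3-ol | O[C@@H]1COc2c(OC)c(OC)c(OC)cc2C1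
F2 | step 8 | 6,7,8-trimethoxychroman-3-one | O=C1COc2c(OC)c(OC)c(OC)cc2C1
F3 | step 8 | racemic 6,7,8-trimethoxy-3-[2,3,4,6-tetramethoxy-5-(methoxymethoxy)phenyl]chroman-3-ol | COCOc1c(OC)c(OC)c(OC)c(C2(O)COc3c(OC)c(OC)c(OC)cc3C2)c1OC
F4 | step 8 | 6,7,8-trimethoxy-3-[2,3,4,6-tetramethoxy-5-(methoxymethoxy)phenyl]-2H-chromene | COCOc1c(OC)c(OC)c(OC)c(C2=Cc3cc(OC)c(OC)c(OC)c3OC2)c1OC
F5 | step 7 | (S)-epichlorohydrin | ClC[C@@H]1CO1
F6 | step 7 | (2S)-1-chloro-3-[2,3,4,6-tetramethoxy-5-(methoxymethoxy)phenyl]propan-2-ol | COCOc1c(OC)c(OC)c(OC)c(C[C@H](O)CCl)c1OC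
F7 | step 7 | (2S)-2-{[2,3,4,6-tetramethoxy-5-(methoxymethoxy)phenyl]methyl}oxirane | COCOc1c(OC)c(OC)c(OC)c(C[C@H]2CO2)c1OC
F8 | step 4 | (R)-glycidol | OC[C@@H]1CO1
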